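A direct plan would start from all-E-geranylgeraniol A1, epoxidise the allylic 2,3-alkene of A1 with Ti(OiPr)4, diethyl D-tartrate and t-BuOOH to the epoxy alcohol A2, isomerise A2 with Ti(OiPr)4 to the 3-methylidene-1,2-diol A3, acetylate it to the diacetate A4 and close rings A and B of A4 in one chiral-acid-catalysed polyene cyclisation to the target.
Weakest, the final cation–olefin bicyclisation: it would have to set C5, C9 and C10 by catalyst control alone, next to a remote C14 centre that relays nothing, and end by loss of H-7 only. The 8(17)-ene, the 8-ene, the 8-ol and diastereomers would appear in the last step, and the acid would also meet the 1,1-disubstituted alkene and an allylic acetate.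
Second, the epoxide-to-allylic-alcohol isomerisation: the proton would have to leave the C3 methyl and not the chain CH2, in competition with opening by isopropoxide, and it needs stoichiometric titanium.
Third, the way the stereocentres are set: C14 and the three decalin centres would come from two unrelated reagents, so any loss of selectivity in either would end as a hard-to-separate diastereomer of an oily diterpene.

**Retrosynthetic overview**
Ring B with the C8 methyl, the C7=C8 alkene and the C5 stereocentre, together with C4 and one of its methyls, is (R)-carvone atom for atom. Ring B would therefore be bought and ring A closed onto it, the reverse of the ring order of a polyene cyclisation.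
C3–C4 (key): a hydrogen-atom-transfer radical cyclisation would turn the isopropenyl group into the quaternary C4 and close ring A onto a 2-sulfonylallyl arm. That arm is put on C10 by enolate alkylation trans to the isopropenyl group (C10–C1), which fixes C10 and the trans fusion from C5.
C9–C11: the complete side chain, with C14 taken from D-glyceraldehyde, would add to the C9 ketone. Palladium–formate hydrogenolysis of the tertiary allylic carbonate would then set 9α-H and leave the alkene where carvone had it.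
So no cyclisation terminus decides the alkene position, every decalin centre is relayed from C5, C14 needs no epoxide isomerisation, and the two halves meet late.
Key step: step 5

Assumption: the 2-sulfonylallyl bromide is not treated as a stock chemical and is made in steps 1 and 2.
Remark: the bicyclic sulfone and its successors would be carried as both epimers at the sulfonyl-bearing carbon (C2 of the labdane skeleton), which becomes CH2 in step 12.

Step 1
Reactants: 1 phenyl vinyl sulfone (ethenesulfonylbenzene; commercial)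
Product: 2 2-(phenylsulfonyl)prop-2-en-1-ol
Conditions: aq. CH2O (37 %), DABCO (1 equiv), dioxane/H2O, rt
Reagents that add atoms: formaldehyde, C=O
Why: Morita–Baylis–Hillman reaction: DABCO adds to the vinyl sulfone, the α-sulfonyl carbanion is trapped by formaldehyde and loss of the amine returns the 2-substituted allylic alcohol, a reaction type known for aryl vinyl sulfones.

Step 2
Reactants: 2 2-(phenylsulfonyl)prop-2-en-1-ol
Product: 3 3-bromo-2-(phenylsulfonyl)prop-1-ene
Conditions: PBr3 (0.4 equiv), Et2O, 0 °C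
Reagents that add atoms: phosphorus tribromide, BrP(Br)Br
Why: Bromination of the primary allylic alcohol with PBr3 (SN2 and SN2′ attack give the same bromide because the allyl unit is 2-substituted) should give the doubly activated allylating agent for step 4.

Step 3
Reactants: 4 (R)-(−)-carvone [(5R)-2-methyl-5-(prop-1-en-2-yl)cyclohex-2-en-1-one; commercial]
Product: 6 (5R)-2,6-dimethyl-5-(prop-1-en-2-yl)cyclohex-2-en-1-one (6-methylcarvone; both C-6 epimers), via carvone lithium dienolate 5 (not isolated)
Conditions: LiN(i-Pr)2 (1.1 equiv), THF, −78 °C; MeI, −78 → 0 °C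
Reagents that add atoms: iodomethane, CI
Why: Kinetic α′-deprotonation of the enone and C-methylation of the cross-conjugated lithium dienolate (enolate alkylation) should install the future C20 methyl; the new centre need not be controlled because it is planarised again in step 4.

Step 4
Reactants: 6 (5R)-2,6-dimethyl-5-(prop-1-en-2-yl)cyclohex-2-en-1-one; 3 3-bromo-2-(phenylsulfonyl)prop-1-ene
Product: 8 (5S,6S)-2,6-dimethyl-6-[2-(phenylsulfonyl)prop-2-en-1-yl]-5-(prop-1-en-2-yl)cyclohex-2-en-1-one, via methylcarvone lithium enolate 7 (not isolated)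
Conditions: LiN(i-Pr)2 (1.2 equiv), THF, −78 → −20 °C; 3, −78 °C → rt
Reagents that add atoms: none
Why: Second enolate alkylation, here an addition–elimination (SN2′) on the 2-sulfonylallyl bromide: the tetrasubstituted enolate should be attacked on the face opposite to the neighbouring isopropenyl group at C5, so that the new CH2 arm (C1) is trans and the methyl (C20) cis to it, which sets the quaternary C10 and with it the later trans ring fusion.

Step 5
Reactants: 8 (5S,6S)-2,6-dimethyl-6-[2-(phenylsulfonyl)prop-2-en-1-yl]-5-(prop-1-en-2-yl)cyclohex-2-en-1-one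
Product: 10 (4aS,8aS)-2,5,5,8a-tetramethyl-7-(phenylsulfonyl)-4a,5,6,7,8,8a-hexahydronaphthalen-1(4H)-one (trans-fused; both C-7 epimers), via tertiary C-4 radical 9 (not isolated)
Conditions: Fe(acac)3 (0.5 equiv), PhSiH3 (2.5 equiv), EtOH/(CH2OH)2 5:1, 0.02 M, 60 °C
Reagents that add atoms: none
Why: PhSiH3 and Fe(acac)3 in ethanol form an iron hydride that transfers a hydrogen atom to the CH2 terminus of the electron-rich isopropenyl group (Markovnikov, Mukaiyama-type hydrogen-atom transfer), which completes the gem-dimethyl pair and gives the tertiary radical 9 at C4. This nucleophilic radical adds to the unsubstituted terminus (C3) of the 2-sulfonylallyl acceptor, so the C3–C4 bond, the quaternary C4 and ring A form in one event, after which the α-sulfonyl radical is reduced by divalent iron and protonated by ethanol. The closest known reaction type is the iron-mediated reductive olefin–olefin coupling (hydrogen-atom-transfer-initiated Giese addition), known between and within molecules with vinyl sulfones, enones and acrylates and tolerant of new quaternary carbons. Ring A closes in the 6-endo-trig mode, favoured over 5-exo because polarity and sterics steer the radical to the CH2 end of the α-substituted acceptor and away from the sulfonyl-bearing carbon. No stereocentre of the target is created (the sulfonyl-bearing C2 is lost in step 12); the trans ring fusion is inherited from the trans arrangement of the two arms fixed in step 4, which can bridge only through the diequatorial conformer. The step needs hydrogen-atom transfer to the isopropenyl group in preference to the enone and the vinyl sulfone, which their electron-poor character secures, and ring closure faster than reduction of 9, which the strong acceptor and high dilution secure.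

Step 6
Reactants: 11 (R)-2,2-dimethyl-1,3-dioxolane-4-carbaldehyde (2,3-O-isopropylidene-D-glyceraldehyde; commercial)
Product: 12 (4S)-4-ethynyl-2,2-dimethyl-1,3-dioxolane
Conditions: dimethyl (1-diazo-2-oxopropyl)phosphonate, K2CO3, MeOH, 0 °C → rt
Reagents that add atoms: dimethyl (1-diazo-2-oxopropyl)phosphonate, COP(=O)(OC)C(=[N+]=[N-])C(C)=O
Why: Seyferth–Gilbert homologation with the Ohira–Bestmann reagent converts the aldehyde into the terminal alkyne under carbonate conditions mild enough to keep the α-alkoxy stereocentre (the future C14; its descriptor changes from R to S only through the CIP ranks).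

Step 7
Reactants: 12 (4S)-4-ethynyl-2,2-dimethyl-1,3-dioxolane
Product: 14 (4R)-4-(1-iodoethenyl)-2,2-dimethyl-1,3-dioxolane (same spatial arrangement as in 12), via alpha-alkenylalane 13 (not isolated)
Conditions: i-Bu2AlH (1.3 equiv), Ni(dppp)Cl2 (3 mol %), THF, 0 °C → rt; then N-iodosuccinimide, 0 °C
Reagents that add atoms: N-iodosuccinimide, O=C1CCC(=O)N1I
Why: Nickel-catalysed α-selective (Markovnikov) hydroalumination of the terminal alkyne with the bisphosphine complex Ni(dppp)Cl2, followed by iodinolysis of the C–Al bond, should give the 2-iodo-1-alkene that carries C13 and the future methylidene carbon C16.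

Step 8
Reactants: 14 (4R)-4-(1-iodoethenyl)-2,2-dimethyl-1,3-dioxolane
Product: 16 3-[(4S)-2,2-dimethyl-1,3-dioxolan-4-yl]but-3-en-1-ol, via alkenyllithium 15 (not isolated)
Conditions: t-BuLi (2.0 equiv), Et2O, −78 °C; ethylene oxide, BF3·OEt2, −78 °C
Reagents that add atoms: ethylene oxide, C1CO1
Why: Iodine–lithium exchange and BF3-assisted ring opening of ethylene oxide by the alkenyllithium (epoxide alkylation) add C12 and C11 as a 2-hydroxyethyl group without touching the stereocentre.

Step 9
Reactants: 16 3-[(4S)-2,2-dimethyl-1,3-dioxolan-4-yl]but-3-en-1-ol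
Product: 17 (4S)-4-(4-iodobut-1-en-2-yl)-2,2-dimethyl-1,3-dioxolane
Conditions: I2, PPh3, imidazole, CH2Cl2, 0 °C → rt
Reagents that add atoms: iodine, II
Why: Appel-type iodination of the primary alcohol under imidazole buffering, which leaves the acid-labile acetonide and the alkene intact.

Step 10
Reactants: 17 (4S)-4-(4-iodobut-1-en-2-yl)-2,2-dimethyl-1,3-dioxolane; 10 (4aS,8aS)-2,5,5,8a-tetramethyl-7-(phenylsulfonyl)-4a,5,6,7,8,8a-hexahydronaphthalen-1(4H)-one
Product: 21 methyl (1S,4aS,8aS)-1-{3-[(4S)-2,2-dimethyl-1,3-dioxolan-4-yl]but-3-en-1-yl}-2,5,5,8a-tetramethyl-7-(phenylsulfonyl)-1,4,4a,5,6,7,8,8a-octahydronaphthalen-1-yl carbonate (both C-7 epimers), via alkyllithium 18 (not isolated), via organocerium reagent 19 (not isolated), via cerium alkoxide 20 (not isolated)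
Conditions: 17, t-BuLi (2.0 equiv), Et2O/pentane, −78 °C; anhydrous CeCl3, THF, −78 °C; 10, −78 → −40 °C; ClCO2Me, −78 → 0 °C
Reagents that add atoms: methyl chloroformate, COC(Cl)=O
Why: Organocerium 1,2-addition to the hindered enone (the low basicity of RCeCl2 avoids deprotonation next to the sulfone) is expected on the α face, anti to the axial C10 methyl, so that the C9 oxygen is β and the side chain α, and the tertiary alkoxide is acylated in the same flask (chloroformate trapping) to the allylic carbonate needed for step 11.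

Step 11
Reactants: 21 methyl (1S,4aS,8aS)-1-{3-[(4S)-2,2-dimethyl-1,3-dioxolan-4-yl]but-3-en-1-yl}-2,5,5,8a-tetramethyl-7-(phenylsulfonyl)-1,4,4a,5,6,7,8,8a-octahydronaphthalen-1-yl carbonate
Product: 22 (4S)-4-{4-[(1S,4aS,8aS)-2,5,5,8a-tetramethyl-7-(phenylsulfonyl)-1,4,4a,5,6,7,8,8a-octahydronaphthalen-1-yl]but-1-en-2-yl}-2,2-dimethyl-1,3-dioxolane (both C-7 epimers)
Conditions: Pd(OAc)2 (5 mol %), n-Bu3P (20 mol %), HCO2H (3 equiv), Et3N (3 equiv), THF, 50 °C
Reagents that add atoms: none
Why: Palladium-catalysed formate hydrogenolysis of an allylic carbonate (Tsuji–Trost-type reduction): zerovalent palladium ionises the tertiary C9–O bond with inversion so that the metal sits on the α face of the C7–C8–C9 allyl unit, the formate ligand loses CO2 and the hydride passes from palladium to the more substituted terminus C9 on that same face, which should give 9α-H with the side chain β (equatorial) and leave the alkene at C7=C8, the less substituted olefin that this reduction characteristically forms.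

Step 12
Reactants: 22 (4S)-4-{4-[(1S,4aS,8aS)-2,5,5,8a-tetramethyl-7-(phenylsulfonyl)-1,4,4a,5,6,7,8,8a-octahydronaphthalen-1-yl]but-1-en-2-yl}-2,2-dimethyl-1,3-dioxolane
Product: 24 (2S)-3-methylidene-5-[(1S,4aS,8aS)-2,5,5,8a-tetramethyl-1,4,4a,5,6,7,8,8a-octahydronaphthalen-1-yl]pentane-1,2-diol, via desulfonylated acetonide 23 (not isolated)
Conditions: Mg turnings, HgCl2 (5 mol %), EtOH/THF, rt; then 1 M aq. HCl, rt
Reagents that add atoms: none
Why: Single-electron reductive desulfonylation of the alkyl phenyl sulfone removes the activating group that served the ring closure and leaves CH2 at C2, and acidification of the same flask hydrolyses the isopropylidene acetal to the diol (acetal hydrolysis); no stereocentre is touched.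

Step 13
Reactants: 24 (2S)-3-methylidene-5-[(1S,4aS,8aS)-2,5,5,8a-tetramethyl-1,4,4a,5,6,7,8,8a-octahydronaphthalen-1-yl]pentane-1,2-diol
Product: 25 (2S)-3-methylidene-5-[(1S,4aS,8aS)-2,5,5,8a-tetramethyl-1,4,4a,5,6,7,8,8a-octahydronaphthalen-1-yl]pentane-1,2-diyl diacetate (CNP0289003.1)
Conditions: Ac2O (3 equiv), pyridine, DMAP (5 mol %), CH2Cl2, 0 °C → rt
Reagents that add atoms: acetic anhydride, CC(=O)OC(C)=O
Why: Nucleophilic-catalysis (DMAP) acetylation of the primary and the secondary allylic hydroxyl under basic conditions that affect neither alkene nor any stereocentre.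

**Compound list**
1 | phenyl vinyl sulfone (ethenesulfonylbenzene) | C=CS(=O)(=O)c1ccccc1 | starting material
2 | 2-(phenylsulfonyl)prop-2-en-1-ol | C=C(CO)S(=O)(=O)c1ccccc1 | intermediate
3 | 3-bromo-2-(phenylsulfonyl)prop-1-ene | C=C(CBr)S(=O)(=O)c1ccccc1 | intermediate
4 | (R)-(−)-carvone, (5R)-2-methyl-5-(prop-1-en-2-yl)cyclohex-2-en-1-one | CC1=CC[C@@H](C(C)=C)CC1=O | starting material
5 | lithium dienolate of carvone (O–Li on C-1, C1=C6 and C2=C3 double bonds, C-5 unchanged) | CC1=CC[C@@H](C(C)=C)C=C1O[Li] | intermediate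
6 | (5R)-2,6-dimethyl-5-(prop-1-en-2-yl)cyclohex-2-en-1-one, 6-methylcarvone (both C-6 epimers) | CC1=CC[C@@H](C(C)=C)C(C)C1=O | intermediate
7 | lithium enolate of 6 (O–Li on C-1, C1=C6 double bond bearing the 6-methyl, C-5 unchanged) | CC1=CC[C@@H](C(C)=C)C(C)=C1O[Li] | intermediate
8 | (5S,6S)-2,6-dimethyl-6-[2-(phenylsulfonyl)prop-2-en-1-yl]-5-(prop-1-en-2-yl)cyclohex-2-en-1-one (sulfonylallyl arm trans to isopropenyl) | CC1=CC[C@@H](C(C)=C)[C@](C)(CC(=C)S(=O)(=O)c2ccccc2)C1=O | intermediate
9 | tertiary propan-2-yl radical formed from 8 by hydrogen-atom transfer to the isopropenyl CH2 (ring centres as in 8) | CC1=CC[C@@H]([C](C)C)[C@](C)(CC(=C)S(=O)(=O)c2ccccc2)C1=O | intermediate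
10 | (4aS,8aS)-2,5,5,8a-tetramethyl-7-(phenylsulfonyl)-4a,5,6,7,8,8a-hexahydronaphthalen-1(4H)-one (trans-fused; both C-7 epimers) | CC1=CC[C@H]2C(C)(C)CC(S(=O)(=O)c3ccccc3)C[C@]2(C)C1=O | intermediate
11 | (R)-2,2-dimethyl-1,3-dioxolane-4-carbaldehyde (2,3-O-isopropylidene-D-glyceraldehyde) | O=C[C@H]1COC(C)(C)O1 | starting material
12 | (4S)-4-ethynyl-2,2-dimethyl-1,3-dioxolane | C#C[C@H]1COC(C)(C)O1 | intermediate
13 | diisobutyl[1-(2,2-dimethyl-1,3-dioxolan-4-yl)ethenyl]alane (configuration of 12 retained) | CC(C)C[Al](CC(C)C)C(=C)[C@H]1COC(C)(C)O1 | intermediate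
14 | (4R)-4-(1-iodoethenyl)-2,2-dimethyl-1,3-dioxolane (same spatial arrangement as 12) | C=C(I)[C@H]1COC(C)(C)O1 | intermediate
15 | 1-[(4S)-2,2-dimethyl-1,3-dioxolan-4-yl]ethenyllithium | C=C([Li])[C@H]1COC(C)(C)O1 | intermediate
16 | 3-[(4S)-2,2-dimethyl-1,3-dioxolan-4-yl]but-3-en-1-ol | OCCC(=C)[C@H]1COC(C)(C)O1 | intermediate
17 | (4S)-4-(4-iodobut-1-en-2-yl)-2,2-dimethyl-1,3-dioxolane | ICCC(=C)[C@H]1COC(C)(C)O1 | intermediate
18 | {3-[(4S)-2,2-dimethyl-1,3-dioxolan-4-yl]but-3-en-1-yl}lithium | [Li]CCC(=C)[C@H]1COC(C)(C)O1 | intermediate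
19 | dichloro{3-[(4S)-2,2-dimethyl-1,3-dioxolan-4-yl]but-3-en-1-yl}cerium | Cl[Ce](Cl)CCC(=C)[C@H]1COC(C)(C)O1 | intermediate
20 | dichlorocerium (1S,4aS,8aS)-1-{3-[(4S)-2,2-dimethyl-1,3-dioxolan-4-yl]but-3-en-1-yl}-2,5,5,8a-tetramethyl-7-(phenylsulfonyl)-1,4,4a,5,6,7,8,8a-octahydronaphthalen-1-olate (O β, side chain α) | CC1=CC[C@H]2C(C)(C)CC(S(=O)(=O)c3ccccc3)C[C@]2(C)[C@@]1(CCC(=C)[C@H]4COC(C)(C)O4)O[Ce](Cl)Cl | intermediate
21 | methyl (1S,4aS,8aS)-1-{3-[(4S)-2,2-dimethyl-1,3-dioxolan-4-yl]but-3-en-1-yl}-2,5,5,8a-tetramethyl-7-(phenylsulfonyl)-1,4,4a,5,6,7,8,8a-octahydronaphthalen-1-yl carbonate (both C-7 epimers) | CC1=CC[C@H]2C(C)(C)CC(S(=O)(=O)c3ccccc3)C[C@]2(C)[C@@]1(CCC(=C)[C@H]4COC(C)(C)O4)OC(=O)OC | intermediate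
22 | (4S)-4-{4-[(1S,4aS,8aS)-2,5,5,8a-tetramethyl-7-(phenylsulfonyl)-1,4,4a,5,6,7,8,8a-octahydronaphthalen-1-yl]but-1-en-2-yl}-2,2-dimethyl-1,3-dioxolane (both C-7 epimers) | CC1=CC[C@H]2C(C)(C)CC(S(=O)(=O)c3ccccc3)C[C@]2(C)[C@H]1CCC(=C)[C@H]4COC(C)(C)O4 | intermediate
23 | (4S)-4-{4-[(1S,4aS,8aS)-2,5,5,8a-tetramethyl-1,4,4a,5,6,7,8,8a-octahydronaphthalen-1-yl]but-1-en-2-yl}-2,2-dimethyl-1,3-dioxolane | CC1=CC[C@H]2C(C)(C)CCC[C@]2(C)[C@H]1CCC(=C)[C@H]3COC(C)(C)O3 | intermediate
24 | (2S)-3-methylidene-5-[(1S,4aS,8aS)-2,5,5,8a-tetramethyl-1,4,4a,5,6,7,8,8a-octahydronaphthalen-1-yl]pentane-1,2-diol | CC1=CC[C@H]2C(C)(C)CCC[C@]2(C)[C@H]1CCC(=C)[C@H](O)CO | intermediate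
25 | (2S)-3-methylidene-5-[(1S,4aS,8aS)-2,5,5,8a-tetramethyl-1,4,4a,5,6,7,8,8a-octahydronaphthalen-1-yl]pentane-1,2-diyl diacetate, (14S)-labda-7,13(16)-diene-14,15-diyl diacetate | C=C(CC[C@H]1C(C)=CC[C@H]2C(C)(C)CCC[C@]12C)[C@@H](COC(C)=O)OC(C)=O | target

Total step count: 13. Longest linear sequence: 8 steps (steps 6–13 from 11; the line from 1 through steps 1, 2, 4, 5 and 10–13 is equally long; from carvone it is 7).

**Steps most likely to fail**

1. Step 5. The tertiary radical could be quenched by a second hydrogen-atom transfer before it closes ring A (net hydrogenation of the isopropenyl group), or the vinyl sulfone could be reduced. The fallback sets out from 6 and closes the ring by a tin hydride chain reaction on a sulfone-free substrate. 6 would be alkylated (LiN(i-Pr)2; 2,3-dibromopropene) to (5S,6S)-6-(2-bromoprop-2-en-1-yl)-2,6-dimethyl-5-(prop-1-en-2-yl)cyclohex-2-en-1-one F1. HBr in AcOH would add across the isopropenyl group to the tertiary bromide (5R,6S)-6-(2-bromoprop-2-en-1-yl)-5-(2-bromopropan-2-yl)-2,6-dimethylcyclohex-2-en-1-one F2. Slow addition of Bu3SnH with AIBN in benzene at 80 °C would form the same C4 radical by bromine abstraction, close ring A 6-endo on the bromoalkene and reduce the secondary bromide so formed in the same flask, giving (4aS,8aS)-2,5,5,8a-tetramethyl-4a,5,6,7,8,8a-hexahydronaphthalen-1(4H)-one F3. Addition of organocerium 19 and trapping with ClCO2Me would give methyl (1S,4aS,8aS)-1-{3-[(4S)-2,2-dimethyl-1,3-dioxolan-4-yl]but-3-en-1-yl}-2,5,5,8a-tetramethyl-1,4,4a,5,6,7,8,8a-octahydronaphthalen-1-yl carbonate F4. The palladium–formate conditions of step 11 would then bring it back to the route at 23.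

2. Step 11. Poor facial selectivity in the addition of step 10 would be carried into C9, and the hydride could go to C7 or the allyl complex could lose a proton to a diene. The fallback sets out from 10 and does not depend on the carbinol configuration. 10 and 19, quenched with water instead of the chloroformate, would give (4aS,8aS)-1-{3-[(4S)-2,2-dimethyl-1,3-dioxolan-4-yl]but-3-en-1-yl}-2,5,5,8a-tetramethyl-7-(phenylsulfonyl)-1,4,4a,5,6,7,8,8a-octahydronaphthalen-1-ol F5 (either C-1 epimer). Oxidative 1,3-transposition with pyridinium chlorochromate [C5H5NH][CrO3Cl] and NaOAc in CH2Cl2 (Babler–Dauben oxidation) would give (4aS,8aS)-4-{3-[(4S)-2,2-dimethyl-1,3-dioxolan-4-yl]but-3-en-1-yl}-3,4a,8,8-tetramethyl-6-(phenylsulfonyl)-4a,5,6,7,8,8a-hexahydronaphthalen-2(1H)-one F6. Luche reduction (NaBH4, CeCl3·7H2O, MeOH), by axial hydride attack, would give the equatorial alcohol (2S,4aS,8aS)-4-{3-[(4S)-2,2-dimethyl-1,3-dioxolan-4-yl]but-3-en-1-yl}-3,4a,8,8-tetramethyl-6-(phenylsulfonyl)-1,2,4a,5,6,7,8,8a-octahydronaphthalen-2-ol F7. Myers reductive transposition (2-nitrobenzenesulfonylhydrazide, PPh3, diethyl azodicarboxylate, THF, −30 °C → rt) would invert the carbinol carbon to the α-diazene, whose sigmatropic loss of N2 delivers hydrogen to C9 on the α face and moves the alkene to C7=C8. This returns to the route at 22.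

3. Step 7. Regiocontrol of the hydroalumination could be lost, because the propargylic oxygen can steer aluminium to the terminal carbon, or the alkyne C–H could be deprotonated. The fallback sets out from 12 and replaces hydrometalation by haloboration. B-bromo-9-borabicyclo[3.3.1]nonane in CH2Cl2 at 0 °C followed by AcOH would give (4R)-4-(1-bromoethenyl)-2,2-dimethyl-1,3-dioxolane F8. Bromine–lithium exchange with t-BuLi and opening of ethylene oxide as in step 8 would return to the route at 16.

**Further compounds**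
F1 | step 5 | (5S,6S)-6-(2-bromoprop-2-en-1-yl)-2,6-dimethyl-5-(prop-1-en-2-yl)cyclohex-2-en-1-one | CC1=CC[C@@H](C(C)=C)[C@](C)(CC(Br)=C)C1=O
F2 | step 5 | (5R,6S)-6-(2-bromoprop-2-en-1-yl)-5-(2-bromopropan-2-yl)-2,6-dimethylcyclohex-2-en-1-one | CC1=CC[C@@H](C(C)(C)Br)[C@](C)(CC(Br)=C)C1=O
F3 | step 5 | (4aS,8aS)-2,5,5,8a-tetramethyl-4a,5,6,7,8,8a-hexahydronaphthalen-1(4H)-one | CC1=CC[C@H]2C(C)(C)CCC[C@]2(C)C1=O
F4 | step 5 | methyl (1S,4aS,8aS)-1-{3-[(4S)-2,2-dimethyl-1,3-dioxolan-4-yl]but-3-en-1-yl}-2,5,5,8a-tetramethyl-1,4,4a,5,6,7,8,8a-octahydronaphthalen-1-yl carbonate | CC1=CC[C@H]2C(C)(C)CCC[C@]2(C)[C@@]1(CCC(=C)[C@H]3COC(C)(C)O3)OC(=O)OC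
F5 | step 11 | (4aS,8aS)-1-{3-[(4S)-2,2-dimethyl-1,3-dioxolan-4-yl]but-3-en-1-yl}-2,5,5,8a-tetramethyl-7-(phenylsulfonyl)-1,4,4a,5,6,7,8,8a-octahydronaphthalen-1-ol (either C-1 epimer) | CC1=CC[C@H]2C(C)(C)CC(S(=O)(=O)c3ccccc3)C[C@]2(C)C1(O)CCC(=C)[C@H]4COC(C)(C)O4
F6 | step 11 | (4aS,8aS)-4-{3-[(4S)-2,2-dimethyl-1,3-dioxolan-4-yl]but-3-en-1-yl}-3,4a,8,8-tetramethyl-6-(phenylsulfonyl)-4a,5,6,7,8,8a-hexahydronaphthalen-2(1H)-one | O=C1C[C@H]2C(C)(C)CC(S(=O)(=O)c3ccccc3)C[C@]2(C)C(CCC(=C)[C@H]4COC(C)(C)O4)=C1C
F7 | step 11 | (2S,4aS,8aS)-4-{3-[(4S)-2,2-dimethyl-1,3-dioxolan-4-yl]but-3-en-1-yl}-3,4a,8,8-tetramethyl-6-(phenylsulfonyl)-1,2,4a,5,6,7,8,8a-octahydronaphthalen-2-ol | O[C@H]1C[C@H]2C(C)(C)CC(S(=O)(=O)c3ccccc3)C[C@]2(C)C(CCC(=C)[C@H]4COC(C)(C)O4)=C1C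
F8 | step 7 | (4R)-4-(1-bromoethenyl)-2,2-dimethyl-1,3-dioxolane | C=C(Br)[C@H]1COC(C)(C)O1
A1 | direct plan | all-E-geranylgeraniol, (2E,6E,10E)-3,7,11,15-tetramethylhexadeca-2,6,10,14-tetraen-1-ol | CC(C)=CCC/C(C)=C/CC/C(C)=C/CC/C(C)=C/CO
A2 | direct plan | (2R,3R)-2,3-epoxygeranylgeraniol | CC(C)=CCC/C(C)=C/CC/C(C)=C/CC[C@@]1(C)O[C@@H]1CO
A3 | direct plan | (2S,6E,10E)-7,11,15-trimethyl-3-methylidenehexadeca-6,10,14-triene-1,2-diol | CC(C)=CCC/C(C)=C/CC/C(C)=C/CCC(=C)[C@H](O)CO
A4 | direct plan | (2S,6E,10E)-7,11,15-trimethyl-3-methylidenehexadeca-6,10,14-triene-1,2-diyl diacetate | CC(C)=CCC/C(C)=C/CC/C(C)=C/CCC(=C)[C@H](OC(C)=O)COC(C)=O
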